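**Plan**
1. Retrosynthetic cuts, in order: the three O–benzyl bonds; C2–C1' (aryl transfer to a chromone); ring C at O1–C2 and C4–C4a (enaminone annulation of an ortho-acetyl phenol); N–CH3; N1''–C2'' (imine reduction); C2''–C6 (aryl ketone from an aryllithium and a lactam).
2. Forward: a ring A unit that is symmetric about the axis through C6 and the para oxygen is acylated at C6, the piperidine closes on that ketone, and only then is ring C built on the single free oxygen para to C6, so either ortho carbon leads to the 6-substituted flavanone.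
3. Enabling feature: N1'' and C2'' of the piperidine meet at a benzylic carbon bound to C6 of ring A, between O5 and O7, so C2'' can be the carbonyl carbon of an aryl δ-amino ketone.
4. Stereochemistry: C2'' (R) comes from ligand-controlled iridium hydrogenation of the cyclic imine; C2 (S) comes from ligand-controlled rhodium 1,4-addition of the 4-(benzyloxy)phenyl group to the chromone. The two centres are set independently.

Key step: step 3

Remark on the chemistry: the ligand antipodes written in steps 3 and 9 are assumed to give (R) at C2'' and (S) at C2; the sense of induction is to be fixed on the first small run and the other antipode used if needed.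
Remark on the chemistry: compounds 1, 3 and 17 are taken as purchased.

**Step 1**
Reactants: 1 3,5-bis(benzyloxy)phenol
Product: 2 [3,5-bis(benzyloxy)phenoxy]triisopropylsilane
Conditions: TIPSCl (1.1 equiv), imidazole (2 equiv), DMF, rt
Reagents that add atoms: triisopropylsilyl chloride, CC(C)[Si](Cl)(C(C)C)C(C)C
Why: Silylation of a phenol with a silyl chloride and imidazole is routine, and the bulky silyl ether masks the future O1 and shields its two ortho carbons from the lithiation that follows.

**Step 2**
Reactants: 2 [3,5-bis(benzyloxy)phenoxy]triisopropylsilane; 3 tert-butyl 2-oxopiperidine-1-carboxylate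
Product: 5 tert-butyl N-{5-[2,6-bis(benzyloxy)-4-(triisopropylsilyloxy)phenyl]-5-oxopentyl}carbamate, via aryllithium 4 (not isolated)
Conditions: n-BuLi (1.1 equiv), TMEDA (1.1 equiv), THF, −20 to 0 °C; then 3, −78 to −40 °C; aq NH4Cl
Reagents that add atoms: none
Why: Directed ortho-metalation should put lithium on the carbon between the two benzyloxy groups, the only site flanked by two coordinating ether oxygens and remote from the silyl group, and the aryllithium then opens the N-Boc lactam at its ring carbonyl (acylation of an organolithium by an N-acyl lactam) to give the Boc-amino ketone on work-up.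

**Step 3**
Reactants: 5 tert-butyl N-{5-[2,6-bis(benzyloxy)-4-(triisopropylsilyloxy)phenyl]-5-oxopentyl}carbamate
Product: 8 (2R)-2-[2,6-bis(benzyloxy)-4-(triisopropylsilyloxy)phenyl]piperidine, via ammonium trifluoroacetate 6 (not isolated), via cyclic imine 7 (not isolated)
Conditions: TFA, CH2Cl2, 0 °C to rt; evaporate; then Ti(OiPr)4 (1.5 equiv), [Ir(cod)Cl]2 (1 mol %), (S,S)-f-Binaphane (2.2 mol %), I2 (10 mol %), H2 (50 bar), toluene/CH2Cl2, 40 °C; aq NaHCO3
Reagents that add atoms: none
Why: TFA cleaves the carbamate to ammonium salt 6 with loss of CO2 and 2-methylpropene, Ti(OiPr)4 frees the amine and takes up water, and the nitrogen adds to the aryl ketone carbon in a 6-exo-trig closure of the piperidine ring, after which dehydration gives endocyclic imine 7. A hydride of trivalent iridium, formed from [Ir(cod)Cl]2, the bisphosphine, I2 and H2, transfers hydride to the protonated C=N and is regenerated by H2. The closest known reaction type is the one-pot N-Boc removal and iridium-catalysed intramolecular asymmetric reductive amination of aryl ω-(Boc-amino)alkyl ketones to 2-arylpyrrolidines and 2-arylpiperidines, which is an asymmetric hydrogenation of 2-aryl cyclic imines. The new stereocentre C2'' is controlled only by the chiral pocket of the ligand, which tells the aryl group from the ring CH2 on the two faces of the iminium. The step needs enantioface selection on a hindered imine; the two ortho benzyloxy groups are identical, so the twisted aryl ring shows the catalyst the same environment in either rotamer. It also needs chemoselectivity: benzyl ethers, the aryl silyl ether and the arene are inert to the homogeneous iridium hydride, and the six-membered ring closure outruns any intermolecular amination.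

**Step 4**
Reactants: 8 (2R)-2-[2,6-bis(benzyloxy)-4-(triisopropylsilyloxy)phenyl]piperidine
Product: 10 (2R)-2-[2,6-bis(benzyloxy)-4-(triisopropylsilyloxy)phenyl]-1-methylpiperidine, via iminium acetate 9 (not isolated)
Conditions: 37% aq HCHO (3 equiv), NaBH(OAc)3 (2 equiv), AcOH (1 equiv), 1,2-dichloroethane, rt; aq NaHCO3
Reagents that add atoms: formaldehyde, C=O
Why: Reductive amination with formaldehyde and NaBH(OAc)3 should methylate the secondary amine through the N-methylene iminium ion under mild conditions that leave the benzylic stereocentre and all ethers untouched.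

**Step 5**
Reactants: 10 (2R)-2-[2,6-bis(benzyloxy)-4-(triisopropylsilyloxy)phenyl]-1-methylpiperidine
Product: 11 3,5-bis(benzyloxy)-4-[(2R)-1-methylpiperidin-2-yl]phenol
Conditions: TBAF (1.1 equiv), AcOH (1.2 equiv), THF, 0 °C
Reagents that add atoms: none
Why: Fluoride-mediated desilylation cleaves the aryl silyl ether while benzyl ethers are inert, and the acetic acid buffer keeps the para-hydroxybenzylic amine away from free phenoxide, which could otherwise open the C2''–N bond through a quinone methide.

**Step 6**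
Reactants: 11 3,5-bis(benzyloxy)-4-[(2R)-1-methylpiperidin-2-yl]phenol
Product: 12 3,5-bis(benzyloxy)-2-iodo-4-[(2R)-1-methylpiperidin-2-yl]phenol
Conditions: TFA (1.1 equiv), then NIS (1.0 equiv), MeCN, −20 °C; aq Na2S2O3/NaHCO3
Reagents that add atoms: N-iodosuccinimide, O=C1CCC(=O)N1I
Why: Electrophilic aromatic iodination should go to one of the two equivalent carbons ortho to the free hydroxyl, the only unsubstituted ring positions, so the site of the later C4–C4a bond is fixed without a regiochemical choice; the amine is kept protonated to prevent N-iodination.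

**Step 7**
Reactants: 12 3,5-bis(benzyloxy)-2-iodo-4-[(2R)-1-methylpiperidin-2-yl]phenol
Product: 14 1-{2,4-bis(benzyloxy)-6-hydroxy-3-[(2R)-1-methylpiperidin-2-yl]phenyl}ethan-1-one, via dilithio phenolate 13 (not isolated)
Conditions: n-BuLi (2.2 equiv), THF, −78 °C; then MeC(O)N(OMe)Me (1.5 equiv), −78 to 0 °C; aq NH4Cl
Reagents that add atoms: N-methoxy-N-methylacetamide, CC(=O)N(C)OC
Why: Deprotonation of the phenol followed by iodine–lithium exchange gives an aryllithium that is acylated once by the Weinreb amide, whose chelated tetrahedral adduct releases the methyl ketone only on work-up.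

**Step 8**
Reactants: 14 1-{2,4-bis(benzyloxy)-6-hydroxy-3-[(2R)-1-methylpiperidin-2-yl]phenyl}ethan-1-one
Product: 16 5,7-bis(benzyloxy)-6-[(2R)-1-methylpiperidin-2-yl]-4H-chromen-4-one, via enaminone 15 (not isolated)
Conditions: DMF-DMA (3 equiv), toluene, 80 °C; evaporate; then conc. aq HCl, CH2Cl2, rt; aq NaHCO3
Reagents that add atoms: N,N-dimethylformamide dimethyl acetal, COC(OC)N(C)C
Why: Condensation of the methyl ketone with the amide acetal gives the enaminone, and acid-promoted conjugate addition of the ortho phenol with loss of dimethylamine closes the pyranone (enaminone route to chromones); only the oxygen para to C6 is free, so ring C can form in one sense only.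

**Step 9**
Reactants: 16 5,7-bis(benzyloxy)-6-[(2R)-1-methylpiperidin-2-yl]-4H-chromen-4-one; 17 [4-(benzyloxy)phenyl]boronic acid
Product: 18 (2S)-5,7-bis(benzyloxy)-2-[4-(benzyloxy)phenyl]-6-[(2R)-1-methylpiperidin-2-yl]-2,3-dihydro-4H-chromen-4-one
Conditions: 17 (3 equiv), [Rh(OH)(cod)]2 (2.5 mol %), (S)-MeO-F12-BIPHEP (6 mol %), toluene/H2O 10:1, 35 °C
Reagents that add atoms: none
Why: In this rhodium-catalysed asymmetric 1,4-addition of an arylboronic acid to a chromone (Hayashi–Miyaura reaction), the aryl complex of monovalent rhodium inserts the C2=C3 bond on the face chosen by the electron-poor atropisomeric bisphosphine and water protonates the rhodium enolate, so C2 is set as S by the catalyst and not by the remote C2'' centre.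

**Step 10**
Reactants: 18 (2S)-5,7-bis(benzyloxy)-2-[4-(benzyloxy)phenyl]-6-[(2R)-1-methylpiperidin-2-yl]-2,3-dihydro-4H-chromen-4-one
Product: 19 (2S)-5,7-dihydroxy-2-(4-hydroxyphenyl)-6-[(2R)-1-methylpiperidin-2-yl]-2,3-dihydro-4H-chromen-4-one
Conditions: H2 (1 atm), 10% Pd/C, EtOAc/MeOH 1:1, rt
Reagents that add atoms: none
Why: Hydrogenolysis of aryl benzyl ethers over Pd/C at room temperature and 1 atm should be faster than cleavage of the cyclic benzylic C2–O1 and C2''–N bonds, and the neutral medium leaves both stereocentres untouched.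

**Compound list**
1 | 3,5-bis(benzyloxy)phenol | Oc1cc(OCc2ccccc2)cc(OCc2ccccc2)c1 | starting material
2 | [3,5-bis(benzyloxy)phenoxy]triisopropylsilane | CC(C)[Si](Oc1cc(OCc2ccccc2)cc(OCc2ccccc2)c1)(C(C)C)C(C)C | intermediate
3 | tert-butyl 2-oxopiperidine-1-carboxylate | CC(C)(C)OC(=O)N1CCCCC1=O | starting material
4 | [2,6-bis(benzyloxy)-4-(triisopropylsilyloxy)phenyl]lithium | [Li]c1c(OCc2ccccc2)cc(O[Si](C(C)C)(C(C)C)C(C)C)cc1OCc1ccccc1 | intermediate
5 | tert-butyl N-{5-[2,6-bis(benzyloxy)-4-(triisopropylsilyloxy)phenyl]-5-oxopentyl}carbamate | CC(C)(C)OC(=O)NCCCCC(=O)c1c(OCc2ccccc2)cc(O[Si](C(C)C)(C(C)C)C(C)C)cc1OCc1ccccc1 | intermediate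
6 | 5-[2,6-bis(benzyloxy)-4-(triisopropylsilyloxy)phenyl]-5-oxopentan-1-aminium trifluoroacetate | [NH3+]CCCCC(=O)c1c(OCc2ccccc2)cc(O[Si](C(C)C)(C(C)C)C(C)C)cc1OCc1ccccc1.[O-]C(=O)C(F)(F)F | intermediate
7 | 6-[2,6-bis(benzyloxy)-4-(triisopropylsilyloxy)phenyl]-2,3,4,5-tetrahydropyridine | C1CCN=C(C1)c1c(OCc2ccccc2)cc(O[Si](C(C)C)(C(C)C)C(C)C)cc1OCc1ccccc1 | intermediate
8 | (2R)-2-[2,6-bis(benzyloxy)-4-(triisopropylsilyloxy)phenyl]piperidine | N1CCCC[C@@H]1c1c(OCc2ccccc2)cc(O[Si](C(C)C)(C(C)C)C(C)C)cc1OCc1ccccc1 | intermediate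
9 | (2R)-2-[2,6-bis(benzyloxy)-4-(triisopropylsilyloxy)phenyl]-1-methylidenepiperidin-1-ium acetate | C=[N+]1CCCC[C@@H]1c1c(OCc2ccccc2)cc(O[Si](C(C)C)(C(C)C)C(C)C)cc1OCc1ccccc1.CC(=O)[O-] | intermediate
10 | (2R)-2-[2,6-bis(benzyloxy)-4-(triisopropylsilyloxy)phenyl]-1-methylpiperidine | CN1CCCC[C@@H]1c1c(OCc2ccccc2)cc(O[Si](C(C)C)(C(C)C)C(C)C)cc1OCc1ccccc1 | intermediate
11 | 3,5-bis(benzyloxy)-4-[(2R)-1-methylpiperidin-2-yl]phenol | CN1CCCC[C@@H]1c1c(OCc2ccccc2)cc(O)cc1OCc1ccccc1 | intermediate
12 | 3,5-bis(benzyloxy)-2-iodo-4-[(2R)-1-methylpiperidin-2-yl]phenol | CN1CCCC[C@@H]1c1c(OCc2ccccc2)cc(O)c(I)c1OCc1ccccc1 | intermediate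
13 | lithium 3,5-bis(benzyloxy)-2-lithio-4-[(2R)-1-methylpiperidin-2-yl]phenolate | CN1CCCC[C@@H]1c1c(OCc2ccccc2)cc(O[Li])c([Li])c1OCc1ccccc1 | intermediate
14 | 1-{2,4-bis(benzyloxy)-6-hydroxy-3-[(2R)-1-methylpiperidin-2-yl]phenyl}ethan-1-one | CN1CCCC[C@@H]1c1c(OCc2ccccc2)cc(O)c(C(C)=O)c1OCc1ccccc1 | intermediate
15 | (2E)-1-{2,4-bis(benzyloxy)-6-hydroxy-3-[(2R)-1-methylpiperidin-2-yl]phenyl}-3-(dimethylamino)prop-2-en-1-one | CN1CCCC[C@@H]1c1c(OCc2ccccc2)cc(O)c(C(=O)/C=C/N(C)C)c1OCc1ccccc1 | intermediate
16 | 5,7-bis(benzyloxy)-6-[(2R)-1-methylpiperidin-2-yl]-4H-chromen-4-one | CN1CCCC[C@@H]1c1c(OCc2ccccc2)cc2occc(=O)c2c1OCc1ccccc1 | intermediate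
17 | [4-(benzyloxy)phenyl]boronic acid | OB(O)c1ccc(OCc2ccccc2)cc1 | starting material
18 | (2S)-5,7-bis(benzyloxy)-2-[4-(benzyloxy)phenyl]-6-[(2R)-1-methylpiperidin-2-yl]-2,3-dihydro-4H-chromen-4-one | CN1CCCC[C@@H]1c1c(OCc2ccccc2)cc2c(c1OCc1ccccc1)C(=O)C[C@@H](c1ccc(OCc3ccccc3)cc1)O2 | intermediate
19 | (2S)-5,7-dihydroxy-2-(4-hydroxyphenyl)-6-[(2R)-1-methylpiperidin-2-yl]-2,3-dihydro-4H-chromen-4-one | CN1CCCC[C@@H]1c1c(O)cc2c(c1O)C(=O)C[C@@H](c1ccc(O)cc1)O2 | target

**Total step count:** 10
**Longest linear sequence:** 10 steps (1 to 19)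

**Steps most likely to fail**

Step 3. Hydride transfer to the twisted, doubly ortho-substituted iminium may be slow, and the catalyst may discriminate its two faces poorly, so conversion or enantiopurity could fall short. The fallback gives up catalytic enantiocontrol and resolves. Setting out from 5, TFA in CH2Cl2 removes the Boc group, Ti(OiPr)4 closes the imine and NaBH4 in MeOH reduces it without a chiral agent to racemic 2-[2,6-bis(benzyloxy)-4-(triisopropylsilyloxy)phenyl]piperidine F1. Preparative chromatography on a chiral stationary phase then separates the enantiomers: the (R)-enantiomer is compound 8, where the route is rejoined, and (2S)-2-[2,6-bis(benzyloxy)-4-(triisopropylsilyloxy)phenyl]piperidine F2 is set aside.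

Step 9. The basic nitrogen may bind rhodium, the 5-benzyloxy group may slow insertion, and the rhodium enolate may open ring C to a chalcone, which would erode the selectivity at C2. The fallback builds ring C by condensation and oxa-Michael closure and relies on separation of diastereomers. Setting out from 14, Claisen–Schmidt condensation with 4-(benzyloxy)benzaldehyde (KOH, EtOH, rt) should give (2E)-1-{2,4-bis(benzyloxy)-6-hydroxy-3-[(2R)-1-methylpiperidin-2-yl]phenyl}-3-[4-(benzyloxy)phenyl]prop-2-en-1-one F3. NaOAc in refluxing EtOH closes ring C to a mixture of 18 and (2R)-5,7-bis(benzyloxy)-2-[4-(benzyloxy)phenyl]-6-[(2R)-1-methylpiperidin-2-yl]-2,3-dihydro-4H-chromen-4-one F4. These are diastereomers because C2'' is fixed, so chromatography or crystallisation should separate them; the unwanted epimer can be re-equilibrated through the chalcone under the same conditions. The route is rejoined at 18.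

Step 2. Deprotonation of a benzylic OCH2 (followed by Wittig rearrangement) may compete with ring lithiation, and the hindered aryllithium may enolise the lactam instead of adding to it. The fallback introduces the benzylic carbon by electrophilic formylation and builds the chain onto it. Setting out from 1, Vilsmeier–Haack formylation (POCl3, DMF) should go mainly para to the hydroxyl and give 2,6-bis(benzyloxy)-4-hydroxybenzaldehyde F5, the ortho-formyl isomer being removed by chromatography. TIPSCl and imidazole give 2,6-bis(benzyloxy)-4-(triisopropylsilyloxy)benzaldehyde F6. 4-Chlorobutylmagnesium bromide F7, made from 1-bromo-4-chlorobutane and Mg in THF, adds to the aldehyde to give 1-[2,6-bis(benzyloxy)-4-(triisopropylsilyloxy)phenyl]-5-chloropentan-1-ol F8. Dess–Martin periodinane buffered with NaHCO3 oxidises it to 1-[2,6-bis(benzyloxy)-4-(triisopropylsilyloxy)phenyl]-5-chloropentan-1-one F9. NaN3 with catalytic NaI in DMF gives 5-azido-1-[2,6-bis(benzyloxy)-4-(triisopropylsilyloxy)phenyl]pentan-1-one F10. Staudinger reduction with PMe3 in wet THF, with Boc2O present to trap the amine before it condenses with the ketone, gives 5, where the route is rejoined.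

**Further compounds**
F1 | step 3 | racemic 2-[2,6-bis(benzyloxy)-4-(triisopropylsilyloxy)phenyl]piperidine | N1CCCCC1c1c(OCc2ccccc2)cc(O[Si](C(C)C)(C(C)C)C(C)C)cc1OCc1ccccc1
F2 | step 3 | (2S)-2-[2,6-bis(benzyloxy)-4-(triisopropylsilyloxy)phenyl]piperidine | N1CCCC[C@H]1c1c(OCc2ccccc2)cc(O[Si](C(C)C)(C(C)C)C(C)C)cc1OCc1ccccc1
F3 | step 9 | (2E)-1-{2,4-bis(benzyloxy)-6-hydroxy-3-[(2R)-1-methylpiperidin-2-yl]phenyl}-3-[4-(benzyloxy)phenyl]prop-2-en-1-one | CN1CCCC[C@@H]1c1c(OCc2ccccc2)cc(O)c(C(=O)/C=C/c2ccc(OCc3ccccc3)cc2)c1OCc1ccccc1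
F4 | step 9 | (2R)-5,7-bis(benzyloxy)-2-[4-(benzyloxy)phenyl]-6-[(2R)-1-methylpiperidin-2-yl]-2,3-dihydro-4H-chromen-4-one | CN1CCCC[C@@H]1c1c(OCc2ccccc2)cc2c(c1OCc1ccccc1)C(=O)C[C@H](c1ccc(OCc3ccccc3)cc1)O2
F5 | step 2 | 2,6-bis(benzyloxy)-4-hydroxybenzaldehyde | O=Cc1c(OCc2ccccc2)cc(O)cc1OCc1ccccc1
F6 | step 2 | 2,6-bis(benzyloxy)-4-(triisopropylsilyloxy)benzaldehyde | O=Cc1c(OCc2ccccc2)cc(O[Si](C(C)C)(C(C)C)C(C)C)cc1OCc1ccccc1
F7 | step 2 | 4-chlorobutylmagnesium bromide | ClCCCC[Mg]Br
F8 | step 2 | 1-[2,6-bis(benzyloxy)-4-(triisopropylsilyloxy)phenyl]-5-chloropentan-1-ol (racemic) | OC(CCCCCl)c1c(OCc2ccccc2)cc(O[Si](C(C)C)(C(C)C)C(C)C)cc1OCc1ccccc1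
F9 | step 2 | 1-[2,6-bis(benzyloxy)-4-(triisopropylsilyloxy)phenyl]-5-chloropentan-1-one | O=C(CCCCCl)c1c(OCc2ccccc2)cc(O[Si](C(C)C)(C(C)C)C(C)C)cc1OCc1ccccc1
F10 | step 2 | 5-azido-1-[2,6-bis(benzyloxy)-4-(triisopropylsilyloxy)phenyl]pentan-1-one | [N-]=[N+]=NCCCCC(=O)c1c(OCc2ccccc2)cc(O[Si](C(C)C)(C(C)C)C(C)C)cc1OCc1ccccc1
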